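**Plan**

1. Retrosynthesis: the C8–O ester bond is cut first (inversion of an 8-epi alcohol). C11=C13 and C7–C11 are then cut together, which opens the γ-lactone (ring C: O6–C6–C7–C11–C12) to an O6 diethylphosphonoacetate on a cis-C7,C8-oxirane. Further cuts are C7=C8 (metathesis), the furanone O–C3 bond, C1–C2 and C3–C4.
2. Forward: the 3(2H)-furanone (ring A) is made first from a hydroxy ynone, the nine-membered oxacycle (ring B) is closed at C7=C8, and ring C with its exo-methylene is built in one flask. The isovalerate and the free C15 hydroxyl come last.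
3. Enabling feature: C6–O, C7–C11 and C8–O lie on three adjacent carbons of ring B, with O6 and C11 cis (cis-fused ring C). This is the imprint of a carbanion tethered to O6 opening a C7,C8-oxirane from the O6 face.
4. Stereochemistry: C10 comes from (S)-lactic acid by alkylation with self-regeneration of the stereocentre, and C6 from a Sharpless kinetic resolution. The 4Z alkene comes from a trans-hydroalumination. C7 and C8 come from epoxidation anti to O6 and SN2 opening at C7, and C8 is finally inverted in a Mitsunobu esterification.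

Key step: step 16

Remark: germacrane numbering is used for all ring atoms (C1 ketone, C2=C3 furanone alkene, C4(C15)=C5, C6 lactone carbinol, C7 ring fusion, C8 carbinol, C9H2, C10(C14) quaternary, C11=C13, C12 lactone carbonyl); paraformaldehyde is counted as formaldehyde, and CIP labels at C6 and C7 change between intermediates only because neighbouring atoms change, not the spatial arrangement, except for SN2 inversion at C7, as in step 16.

**Route**

Step 1
Reactants: 1 (S)-lactic acid
Product: 2 (2S,5S)-2-tert-butyl-5-methyl-1,3-dioxolan-4-one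
Conditions: t-BuCHO, TsOH·H2O (cat.), H2SO4 (cat.), pentane, reflux, Dean–Stark trap; crystallisation from pentane/Et2O, −78 °C
Reagents that add atoms: pivalaldehyde CC(C)(C)C=O
Why: Acid-catalysed acetalisation of an α-hydroxy acid leaves the lactate centre untouched, and the acetal carbon equilibrates toward the cis isomer, which should be obtained pure by crystallisation.

Step 2
Reactants: 2 (2S,5S)-2-tert-butyl-5-methyl-1,3-dioxolan-4-one; 3 allyl bromide
Product: 4 (2S,5R)-2-tert-butyl-5-methyl-5-(prop-2-en-1-yl)-1,3-dioxolan-4-one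
Conditions: LiN(i-Pr)2, THF, −78 °C; then 3, −78 → −20 °C
Reagents that add atoms: none
Why: Enolate alkylation with self-regeneration of the stereocentre (Seebach alkylation): the planar lithium enolate is attacked on the face anti to the tert-butyl group, so the allyl group takes the place of the former hydrogen and the future C10 is set as R.

Step 3
Reactants: 4 (2S,5R)-2-tert-butyl-5-methyl-5-(prop-2-en-1-yl)-1,3-dioxolan-4-one
Product: 5 (2R)-2-hydroxy-N-methoxy-N,2-dimethylpent-4-enamide
Conditions: MeNH(OMe)·HCl, i-PrMgCl, THF, −20 → 0 °C; aq. NH4Cl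
Reagents that add atoms: N,O-dimethylhydroxylamine hydrochloride CNOC.Cl
Why: Weinreb amide formation by aminolysis of the activated acyl acetal with the chloromagnesium amide; the hemiacetal left on oxygen collapses on work-up with loss of pivalaldehyde, and the quaternary centre is not involved.

Step 4
Reactants: 6 propargyl alcohol
Product: 7 tert-butyl(diphenyl)(prop-2-yn-1-yloxy)silane
Conditions: t-BuPh2SiCl, imidazole, CH2Cl2, 0 °C → rt
Reagents that add atoms: tert-butyl(chloro)diphenylsilane CC(C)(C)[Si](Cl)(c1ccccc1)c1ccccc1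
Why: Routine silylation of a primary alcohol; the silyl ether later also keeps the C15 oxygen from directing the hydroalumination.

Step 5
Reactants: 7 tert-butyl(diphenyl)(prop-2-yn-1-yloxy)silane; 8 acrolein
Product: 9 rac-6-{[tert-butyl(diphenyl)silyl]oxy}hex-1-en-4-yn-3-ol
Conditions: n-BuLi, THF, −78 °C; then 8, −78 °C; aq. NH4Cl
Reagents that add atoms: none
Why: 1,2-Addition of a lithium acetylide to an enal at low temperature gives the alkynyl vinyl carbinol (C5–C6 bond) as the racemate.

Step 6
Reactants: 9 rac-6-{[tert-butyl(diphenyl)silyl]oxy}hex-1-en-4-yn-3-ol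
Product: 10 (3R)-6-{[tert-butyl(diphenyl)silyl]oxy}hex-1-en-4-yn-3-ol
Conditions: Ti(Oi-Pr)4 (0.2 equiv), D-(−)-diisopropyl tartrate (0.24 equiv), t-BuOOH (0.6 equiv), 4 Å molecular sieves, CH2Cl2, −20 °C
Reagents that add atoms: none
Why: Sharpless kinetic resolution of a secondary allylic alcohol: with the D-(−)-tartrate the (S)-carbinol should be epoxidised at its vinyl group much faster, leaving the (R)-carbinol that becomes C6.

Step 7
Reactants: 10 (3R)-6-{[tert-butyl(diphenyl)silyl]oxy}hex-1-en-4-yn-3-ol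
Product: 12 (3R,4Z)-6-{[tert-butyl(diphenyl)silyl]oxy}-5-iodohexa-1,4-dien-3-ol, via cyclic vinylalanate 11 (not isolated)
Conditions: NaAlH2(OCH2CH2OMe)2, THF, −20 → 0 °C; then I2, THF, −78 → 0 °C; aq. potassium sodium tartrate, aq. Na2S2O3
Reagents that add atoms: iodine II
Why: Alkoxide-directed trans-hydroalumination of a propargylic alcohol puts hydrogen on C5 and aluminium on C4 in a five-membered O–Al chelate, and iodinolysis with retention gives the vinyl iodide with iodine cis to C6, which fixes the later 4Z geometry.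

Step 8
Reactants: 12 (3R,4Z)-6-{[tert-butyl(diphenyl)silyl]oxy}-5-iodohexa-1,4-dien-3-ol
Product: 13 tert-butyl{[(2Z,4R)-2-iodo-4-(triethylsilyloxy)hexa-2,5-dien-1-yl]oxy}diphenylsilane
Conditions: Et3SiCl, imidazole, CH2Cl2, 0 °C
Reagents that add atoms: chlorotriethylsilane CC[Si](Cl)(CC)CC
Why: Silylation of the secondary alcohol; the triethylsilyl ether stops the cis-enynol from cyclising to a furan in the next steps and can later be removed beside the primary tert-butyldiphenylsilyl ether.

Step 9
Reactants: 13 tert-butyl{[(2Z,4R)-2-iodo-4-(triethylsilyloxy)hexa-2,5-dien-1-yl]oxy}diphenylsilane; 14 ethynylmagnesium bromide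
Product: 16 tert-butyl{[(2E,4R)-2-ethynyl-4-(triethylsilyloxy)hexa-2,5-dien-1-yl]oxy}diphenylsilane, via ethynylzinc bromide 15 (not isolated)
Conditions: 14, ZnBr2, THF, 0 °C; then 13, Pd(PPh3)4 (5 mol %), THF, rt
Reagents that add atoms: none
Why: Negishi coupling of an alkenyl iodide with ethynylzinc bromide under zerovalent palladium forms C3–C4 with retention of the alkene geometry (the label changes from Z to E only through the CIP priorities).

Step 10
Reactants: 5 (2R)-2-hydroxy-N-methoxy-N,2-dimethylpent-4-enamide; 16 tert-butyl{[(2E,4R)-2-ethynyl-4-(triethylsilyloxy)hexa-2,5-dien-1-yl]oxy}diphenylsilane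
Product: 17 (4R,8E,10R)-8-({[tert-butyl(diphenyl)silyl]oxy}methyl)-4-hydroxy-4-methyl-10-(triethylsilyloxy)dodeca-1,8,11-trien-6-yn-5-one
Conditions: 16, n-BuLi, THF, −78 °C; 5, i-PrMgCl (1 equiv), THF, −20 °C; combined, −78 → 0 °C; aq. NH4Cl
Reagents that add atoms: none
Why: Acylation of a lithium acetylide by a Weinreb amide forms C1–C2; the chelated tetrahedral adduct prevents a second addition, and the tertiary hydroxyl is carried as its magnesium alkoxide.

Step 11
Reactants: 17 (4R,8E,10R)-8-({[tert-butyl(diphenyl)silyl]oxy}methyl)-4-hydroxy-4-methyl-10-(triethylsilyloxy)dodeca-1,8,11-trien-6-yn-5-one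
Product: 18 (2R)-5-[(2Z,4R)-1-{[tert-butyl(diphenyl)silyl]oxy}-4-(triethylsilyloxy)hexa-2,5-dien-2-yl]-2-methyl-2-(prop-2-en-1-yl)furan-3(2H)-one
Conditions: (4-CF3C6H4)3PAuCl (5 mol %), AgOSO2CF3 (5 mol %), toluene, rt
Reagents that add atoms: none
Why: Cationic monovalent gold activates the ynone for 5-endo-dig hydroalkoxylation by the tertiary hydroxyl at C3, the established cyclisation of α′-hydroxy ynones to 3(2H)-furanones; no stereocentre is touched.

Step 12
Reactants: 18 (2R)-5-[(2Z,4R)-1-{[tert-butyl(diphenyl)silyl]oxy}-4-(triethylsilyloxy)hexa-2,5-dien-2-yl]-2-methyl-2-(prop-2-en-1-yl)furan-3(2H)-one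
Product: 19 (2Z,4R,5Z,8R)-2-({[tert-butyl(diphenyl)silyl]oxy}methyl)-8-methyl-4-(triethylsilyloxy)-11-oxabicyclo[6.2.1]undeca-1(10),2,5-trien-9-one
Conditions: second-generation Grubbs catalyst RuCl2(=CHPh)(H2IMes)(PCy3) (10 mol %), toluene (1 mM), 80 °C
Reagents that add atoms: none
Why: Ring-closing metathesis of the two terminal alkenes closes ring B at C7=C8 with loss of ethylene; the 4Z alkene holds both chains on the same side of the furanone, and the nine-membered ring can only accommodate a Z alkene.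

Step 13
Reactants: 19 (2Z,4R,5Z,8R)-2-({[tert-butyl(diphenyl)silyl]oxy}methyl)-8-methyl-4-(triethylsilyloxy)-11-oxabicyclo[6.2.1]undeca-1(10),2,5-trien-9-one
Product: 20 (2Z,4R,5Z,8R)-2-({[tert-butyl(diphenyl)silyl]oxy}methyl)-4-hydroxy-8-methyl-11-oxabicyclo[6.2.1]undeca-1(10),2,5-trien-9-one
Conditions: HF·pyridine, pyridine, THF, 0 °C
Reagents that add atoms: none
Why: Buffered fluoride cleaves the secondary triethylsilyl ether much faster than the primary tert-butyldiphenylsilyl ether, and avoids acid that could ionise the bis-allylic carbinol.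

Step 14
Reactants: 20 (2Z,4R,5Z,8R)-2-({[tert-butyl(diphenyl)silyl]oxy}methyl)-4-hydroxy-8-methyl-11-oxabicyclo[6.2.1]undeca-1(10),2,5-trien-9-one
Product: 21 (4Z,6S,7R,8S,10R)-15-{[tert-butyl(diphenyl)silyl]oxy}-7,8-epoxy-6-hydroxy-3,10-epoxygermacra-2,4-dien-1-one (cis-oxirane, oxygen anti to the C6 hydroxyl)
Conditions: m-CPBA, CH2Cl2/aq. NaHCO3, 0 °C
Reagents that add atoms: 3-chloroperoxybenzoic acid OOC(=O)c1cccc(Cl)c1
Why: Prilezhaev epoxidation should pick the isolated cis-alkene over the acceptor-conjugated C4=C5 and furanone alkenes, and because allylic 1,3-strain toward both flanking Z-alkenes places H6 inside and O6 pseudo-equatorial, attack from the ring periphery should set C7 and C8 with the oxirane anti to O6, as peracids do with eight- and nine-membered cycloalk-2-enols.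

Step 15
Reactants: 21 (4Z,6S,7R,8S,10R)-15-{[tert-butyl(diphenyl)silyl]oxy}-7,8-epoxy-6-hydroxy-3,10-epoxygermacra-2,4-dien-1-one; 22 diethylphosphonoacetic acid
Product: 23 (4Z,6S,7S,8S,10R)-15-{[tert-butyl(diphenyl)silyl]oxy}-6-[(diethoxyphosphoryl)acetoxy]-7,8-epoxy-3,10-epoxygermacra-2,4-dien-1-one
Conditions: DCC, DMAP (cat.), CH2Cl2, 0 °C → rt
Reagents that add atoms: none
Why: Steglich esterification of the secondary alcohol under neutral conditions that leave the oxirane and the silyl ether intact.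

Step 16
Reactants: 23 (4Z,6S,7S,8S,10R)-15-{[tert-butyl(diphenyl)silyl]oxy}-6-[(diethoxyphosphoryl)acetoxy]-7,8-epoxy-3,10-epoxygermacra-2,4-dien-1-one; 24 paraformaldehyde
Product: 26 (4Z,6S,7R,8S,10R)-15-{[tert-butyl(diphenyl)silyl]oxy}-8-hydroxy-1-oxo-3,10-epoxygermacra-2,4,11(13)-trien-12,6-olide, via α-phosphono lactone 25 (not isolated)
Conditions: NaN(SiMe3)2 (1.05 equiv), THF, −78 → 40 °C; then (CH2O)n, 0 °C → rt; aq. NH4Cl
Reagents that add atoms: none
Why: The base deprotonates the phosphonoacetate, and the stabilised carbanion C11, held on O6, attacks C7 from the rear of the C7–O oxirane bond (SN2), closing ring C (O6–C6–C7–C11–C12) in a 5-exo-tet mode and releasing the C8 alkoxide; that alkoxide is protonated by the much more acidic α-phosphono lactone 25, whose anion then olefinates formaldehyde (Horner–Wadsworth–Emmons) to give C11=C13. The closest known reactions are the opening of epoxides by phosphonoacetate or malonate anions to α-substituted γ-lactones and the methylenation of α-phosphono-γ-lactones with paraformaldehyde. C7 is the only stereocentre made: it arises by inversion at the oxirane carbon, so it is relayed from C6 through the anti oxirane, and the lactone must be cis-fused because the nucleophile arrives from the O6 face; C8 keeps its oxygen with retention, and C11 ceases to be a stereocentre on olefination. The step needs attack at C7 and not at C8: the short ester tether makes C7 the 5-exo terminus, whereas C8 would demand a 6-endo trajectory that is poorly aligned with the C8–O bond, the same preference shown by tethered nucleophiles on 2,3-epoxy alcohols. Conjugate 1,6-addition of the carbanion to C5 is reversible and the substrate has no hydrogen more acidic than the phosphonoacetate, so the irreversible oxirane opening should drain the anion, and the fast proton transfer should keep the alkoxide from attacking the lactone carbonyl.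

Step 17
Reactants: 26 (4Z,6S,7R,8S,10R)-15-{[tert-butyl(diphenyl)silyl]oxy}-8-hydroxy-1-oxo-3,10-epoxygermacra-2,4,11(13)-trien-12,6-olide; 27 isovaleric acid
Product: 28 (4Z,6S,7R,8R,10R)-15-{[tert-butyl(diphenyl)silyl]oxy}-8-(3-methylbutanoyloxy)-1-oxo-3,10-epoxygermacra-2,4,11(13)-trien-12,6-olide
Conditions: PPh3, DIAD, 27, toluene, 0 °C → rt
Reagents that add atoms: none
Why: Mitsunobu esterification: the carboxylate displaces the C8 oxyphosphonium with inversion, which corrects C8 to R and installs the isovalerate in one operation.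

Step 18
Reactants: 28 (4Z,6S,7R,8R,10R)-15-{[tert-butyl(diphenyl)silyl]oxy}-8-(3-methylbutanoyloxy)-1-oxo-3,10-epoxygermacra-2,4,11(13)-trien-12,6-olide
Product: 29 (4Z,6S,7R,8R,10R)-15-hydroxy-8-(3-methylbutanoyloxy)-1-oxo-3,10-epoxygermacra-2,4,11(13)-trien-12,6-olide (CNP0171896.2)
Conditions: HF·pyridine, THF, 0 °C → rt
Reagents that add atoms: none
Why: Fluoride-mediated desilylation under mildly acidic conditions frees the C15 hydroxyl without base that could add to the exo-methylene lactone or move the ester.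

**Compound list**

1 | (S)-lactic acid | C[C@H](O)C(=O)O | starting material
2 | (2S,5S)-2-tert-butyl-5-methyl-1,3-dioxolan-4-one | C[C@@H]1O[C@H](C(C)(C)C)OC1=O | intermediate
3 | allyl bromide | C=CCBr | starting material
4 | (2S,5R)-2-tert-butyl-5-methyl-5-(prop-2-en-1-yl)-1,3-dioxolan-4-one | C[C@]1(CC=C)O[C@H](C(C)(C)C)OC1=O | intermediate
5 | (2R)-2-hydroxy-N-methoxy-N,2-dimethylpent-4-enamide | C=CC[C@@](C)(O)C(=O)N(C)OC | intermediate
6 | propargyl alcohol | C#CCO | starting material
7 | tert-butyl(diphenyl)(prop-2-yn-1-yloxy)silane | C#CCO[Si](c1ccccc1)(c1ccccc1)C(C)(C)C | intermediate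
8 | acrolein | C=CC=O | starting material
9 | rac-6-{[tert-butyl(diphenyl)silyl]oxy}hex-1-en-4-yn-3-ol | C=CC(O)C#CCO[Si](c1ccccc1)(c1ccccc1)C(C)(C)C | intermediate
10 | (3R)-6-{[tert-butyl(diphenyl)silyl]oxy}hex-1-en-4-yn-3-ol | O[C@H](C=C)C#CCO[Si](c1ccccc1)(c1ccccc1)C(C)(C)C | intermediate
11 | sodium cyclic alkoxy(alkenyl)bis(2-methoxyethoxy)aluminate from 10 (Al bound to O6 and C4, H on C5) | [Na+].COCCO[Al-]1(OCCOC)O[C@H](C=C)C=C1CO[Si](c2ccccc2)(c2ccccc2)C(C)(C)C | intermediate
12 | (3R,4Z)-6-{[tert-butyl(diphenyl)silyl]oxy}-5-iodohexa-1,4-dien-3-ol | O[C@H](C=C)/C=C(/CO[Si](c1ccccc1)(c1ccccc1)C(C)(C)C)I | intermediate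
13 | tert-butyl{[(2Z,4R)-2-iodo-4-(triethylsilyloxy)hexa-2,5-dien-1-yl]oxy}diphenylsilane | CC[Si](CC)(CC)O[C@H](C=C)/C=C(/CO[Si](c1ccccc1)(c1ccccc1)C(C)(C)C)I | intermediate
14 | ethynylmagnesium bromide | C#C[Mg]Br | starting material
15 | ethynylzinc bromide | C#C[Zn]Br | intermediate
16 | tert-butyl{[(2E,4R)-2-ethynyl-4-(triethylsilyloxy)hexa-2,5-dien-1-yl]oxy}diphenylsilane | CC[Si](CC)(CC)O[C@H](C=C)/C=C(/CO[Si](c1ccccc1)(c1ccccc1)C(C)(C)C)C#C | intermediate
17 | (4R,8E,10R)-8-({[tert-butyl(diphenyl)silyl]oxy}methyl)-4-hydroxy-4-methyl-10-(triethylsilyloxy)dodeca-1,8,11-trien-6-yn-5-one | CC[Si](CC)(CC)O[C@H](C=C)/C=C(/CO[Si](c1ccccc1)(c1ccccc1)C(C)(C)C)C#CC(=O)[C@@](C)(CC=C)O | intermediate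
18 | (2R)-5-[(2Z,4R)-1-{[tert-butyl(diphenyl)silyl]oxy}-4-(triethylsilyloxy)hexa-2,5-dien-2-yl]-2-methyl-2-(prop-2-en-1-yl)furan-3(2H)-one | CC[Si](CC)(CC)O[C@H](C=C)/C=C(/CO[Si](c1ccccc1)(c1ccccc1)C(C)(C)C)C1=CC(=O)[C@@](C)(CC=C)O1 | intermediate
19 | (2Z,4R,5Z,8R)-2-({[tert-butyl(diphenyl)silyl]oxy}methyl)-8-methyl-4-(triethylsilyloxy)-11-oxabicyclo[6.2.1]undeca-1(10),2,5-trien-9-one | C[C@@]12C/C=C\[C@@H](O[Si](CC)(CC)CC)/C=C(/CO[Si](c3ccccc3)(c3ccccc3)C(C)(C)C)C(=CC1=O)O2 | intermediate
20 | (2Z,4R,5Z,8R)-2-({[tert-butyl(diphenyl)silyl]oxy}methyl)-4-hydroxy-8-methyl-11-oxabicyclo[6.2.1]undeca-1(10),2,5-trien-9-one | C[C@@]12C/C=C\[C@@H](O)/C=C(/CO[Si](c3ccccc3)(c3ccccc3)C(C)(C)C)C(=CC1=O)O2 | intermediate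
21 | (4Z,6S,7R,8S,10R)-15-{[tert-butyl(diphenyl)silyl]oxy}-7,8-epoxy-6-hydroxy-3,10-epoxygermacra-2,4-dien-1-one (oxirane anti to O6) | O[C@H]1/C=C(/CO[Si](c4ccccc4)(c4ccccc4)C(C)(C)C)C2=CC(=O)[C@@](C)(C[C@@H]3O[C@@H]31)O2 | intermediate
22 | diethylphosphonoacetic acid | CCOP(=O)(CC(=O)O)OCC | starting material
23 | (4Z,6S,7S,8S,10R)-15-{[tert-butyl(diphenyl)silyl]oxy}-6-[(diethoxyphosphoryl)acetoxy]-7,8-epoxy-3,10-epoxygermacra-2,4-dien-1-one | CCOP(=O)(CC(=O)O[C@H]1/C=C(/CO[Si](c4ccccc4)(c4ccccc4)C(C)(C)C)C2=CC(=O)[C@@](C)(C[C@@H]3O[C@@H]31)O2)OCC | intermediate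
24 | paraformaldehyde (formaldehyde source) | C=O | starting material
25 | (4Z,6S,7R,8S,10R)-15-{[tert-butyl(diphenyl)silyl]oxy}-11-(diethoxyphosphoryl)-8-hydroxy-1-oxo-3,10-epoxygermacra-2,4-dien-12,6-olide (both C11 epimers) | CCOP(=O)(OCC)C1C(=O)O[C@H]2/C=C(/CO[Si](c4ccccc4)(c4ccccc4)C(C)(C)C)C3=CC(=O)[C@@](C)(C[C@H](O)[C@@H]12)O3 | intermediate
26 | (4Z,6S,7R,8S,10R)-15-{[tert-butyl(diphenyl)silyl]oxy}-8-hydroxy-1-oxo-3,10-epoxygermacra-2,4,11(13)-trien-12,6-olide | C=C1C(=O)O[C@H]2/C=C(/CO[Si](c4ccccc4)(c4ccccc4)C(C)(C)C)C3=CC(=O)[C@@](C)(C[C@H](O)[C@@H]12)O3 | intermediate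
27 | isovaleric acid | CC(C)CC(=O)O | starting material
28 | (4Z,6S,7R,8R,10R)-15-{[tert-butyl(diphenyl)silyl]oxy}-8-(3-methylbutanoyloxy)-1-oxo-3,10-epoxygermacra-2,4,11(13)-trien-12,6-olide | C=C1C(=O)O[C@H]2/C=C(/CO[Si](c4ccccc4)(c4ccccc4)C(C)(C)C)C3=CC(=O)[C@@](C)(C[C@@H](OC(=O)CC(C)C)[C@@H]12)O3 | intermediate
29 | (4Z,6S,7R,8R,10R)-15-hydroxy-8-(3-methylbutanoyloxy)-1-oxo-3,10-epoxygermacra-2,4,11(13)-trien-12,6-olide (CNP0171896.2) | C=C1C(=O)O[C@H]2/C=C(/CO)C3=CC(=O)[C@@](C)(C[C@@H](OC(=O)CC(C)C)[C@@H]12)O3 | target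

**Step count and risks**

Total step count: 18. Longest linear sequence: 15 steps (steps 4 to 18, from propargyl alcohol 6 to 29).

Steps most likely to fail:

1. Step 16. The ester-tethered carbanion may fail to reach the rear of C7 because the ester prefers its s-trans form, may be held up in reversible addition to C5, or the C8 alkoxide may shift the lactone before it is protonated. The fallback sets out from 21 and separates C–C bond formation from the methylenation. DCC/DMAP esterification of 21 with the known 2-(phenylselanyl)propanoic acid, CC([Se]c1ccccc1)C(=O)O, would give the O6 2-(phenylselanyl)propanoate F1. LiN(i-Pr)2 in THF (−78 → 0 °C) would then form the more nucleophilic, non-stabilised ester enolate, which should open the oxirane at C7 in the same 5-exo sense to give the 11-methyl-11-(phenylselanyl) lactone F2. Oxidation with H2O2/pyridine in CH2Cl2 at 0 °C and selenoxide syn-elimination toward the methyl group would return to the route at 26.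

2. Step 17. Displacement at the C8 oxyphosphonium, flanked by the ring-fusion carbon C7 and by C9 next to the quaternary C10, may be slower than E2 elimination, and the phosphine may add to the exo-methylene lactone. The fallback sets out from 26 and replaces the substitution by an oxidation–reduction–acylation sequence. Dess–Martin periodinane (CH2Cl2, NaHCO3, 0 °C) would give the 8-ketone F3. Luche reduction (NaBH4, CeCl3·7H2O, MeOH, −78 °C) should deliver hydride to the face away from the C7–C11 bond and give the 8R alcohol F4. DCC/DMAP esterification with 27 would return to the route at 28.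

3. Step 14. The peracid may deliver oxygen to the face syn to O6 if ring B adopts another conformer (poor facial selectivity), or may oxidise C4=C5 in competition. The fallback sets out from 20 and delivers the oxirane oxygen to the face opposite to the one an electrophile attacks. NBS in THF/H2O at 0 °C would form the bromonium ion on the exposed face, and water should open it at C8, remote from the electron-withdrawing C6–O bond, to give the trans bromohydrin F5. K2CO3 in MeOH would then close the oxirane by displacement of bromide at C7 with inversion and return to the route at 21.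

**Further compounds**

F1 | step 16 | O6 2-(phenylselanyl)propanoate of 21 (both epimers at the selenium-bearing carbon) | CC([Se]c5ccccc5)C(=O)O[C@H]1/C=C(/CO[Si](c4ccccc4)(c4ccccc4)C(C)(C)C)C2=CC(=O)[C@@](C)(C[C@@H]3O[C@@H]31)O2
F2 | step 16 | 15-{[tert-butyl(diphenyl)silyl]oxy}-8-hydroxy-11-methyl-11-(phenylselanyl)-1-oxo-3,10-epoxygermacra-2,4-dien-12,6-olide (ring centres as in 26, both C11 epimers) | CC1([Se]c5ccccc5)C(=O)O[C@H]2/C=C(/CO[Si](c4ccccc4)(c4ccccc4)C(C)(C)C)C3=CC(=O)[C@@](C)(C[C@H](O)[C@@H]12)O3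
F3 | step 17 | 8-ketone from 26: 15-{[tert-butyl(diphenyl)silyl]oxy}-1,8-dioxo-3,10-epoxygermacra-2,4,11(13)-trien-12,6-olide | C=C1C(=O)O[C@H]2/C=C(/CO[Si](c4ccccc4)(c4ccccc4)C(C)(C)C)C3=CC(=O)[C@@](C)(CC(=O)[C@@H]12)O3
F4 | step 17 | 8R alcohol (C8 epimer of 26) | C=C1C(=O)O[C@H]2/C=C(/CO[Si](c4ccccc4)(c4ccccc4)C(C)(C)C)C3=CC(=O)[C@@](C)(C[C@@H](O)[C@@H]12)O3
F5 | step 14 | bromohydrin from 20: 7-bromo-6,8-dihydroxy compound, Br at C7 cis to O6 and OH at C8 trans to Br | O[C@H]1/C=C(/CO[Si](c4ccccc4)(c4ccccc4)C(C)(C)C)C2=CC(=O)[C@@](C)(C[C@H](O)[C@H]1Br)O2
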